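**Retrosynthetic overview**

1. The target gibberellin (21) ⇐ demethylation of diester 20 ⇐ key step: Mn(OAc)3 oxidation of malonate 19. The malonyl radical closes ring A 6-endo onto the C5=C10 alkene (C4–C5 bond), and the oxidised C10 centre is captured by a malonate ester as the 19,10-lactone.
2. 19 ⇐ B-alkyl Suzuki coupling of enol triflate 14 (from C10 ketone 13) with the 9-BBN adduct of dimethyl allylmalonate 17.
3. 13 ⇐ ring D by Nozaki–Hiyama–Kishi closure of a C8 2-bromoallyl arm onto the C13 ketone (9 → 10); quaternary C8 from a Hosomi–Sakurai addition to enone 7.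
4. 7 ⇐ ring B by intramolecular Stork–Danheiser addition of the lactone enolate of 5; 5 from cyclohexane-1,3-dione (ring C) and methyl 4-oxobutanoate by an asymmetric anti boron aldol reaction and lactonisation.
5. Ring order: C (from 1) → B → D → A together with the lactone.

Conventions and assumptions:
- Gibberellane numbering (C1–C19) is used for all intermediates.
- β is the face of ring B that carries H5, H9 and the C15–C16 bridge in the target; α is the face of the lactone oxygen and C14.
- "Anti" refers to C11 and the C10 oxygen on the C8–C9–C10–C5 chain.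
- Bis(menthylmethyl)chloroborane is chlorobis{[(1R,2S,5R)-2-isopropyl-5-methylcyclohexyl]methyl}borane, made from (−)-menthone. It is assumed to favour the (9S,10S) adduct; if its sense of induction is the opposite, the enantiomeric reagent from (+)-menthone is used.

**Route**

Step 1
Reactants: 1 cyclohexane-1,3-dione
Product: 2 3-methoxycyclohex-2-en-1-one
Conditions: MeOH, TsOH·H2O (2 mol %), 3 Å molecular sieves, 50 °C
Reagents that add atoms: methanol (CO)
Why: Acid-catalysed enol etherification of the 1,3-dione gives the vinylogous ester, which masks the C13 ketone, leaves C8 as the carbonyl for the later Stork–Danheiser transposition and carries the same alkoxy group as ester 3, so that no alkoxy exchange can occur in step 2.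

Step 2
Reactants: 2 3-methoxycyclohex-2-en-1-one; 3 methyl 4-oxobutanoate
Product: 5 (5S)-5-[(1S)-4-methoxy-2-oxocyclohex-3-en-1-yl]oxolan-2-one, via hydroxy ester 4 (not isolated)
Conditions: bis(menthylmethyl)chloroborane (1.3 equiv), Et3N (1.5 equiv), CH2Cl2, −78 → 0 °C; 3 (1.2 equiv), −78 → −20 °C; MeOH, pH 7 buffer, 30% H2O2, 0 °C; then TsOH·H2O (5 mol %), toluene, 40 °C; chromatography, recrystallisation
Reagents that add atoms: none
Why: Boron-mediated aldol reaction: soft enolisation at C9 gives the ring-locked E enol borinate, whose closed Zimmerman–Traxler transition state delivers the anti (9S,10S) adduct with the enolate face chosen by the menthylmethyl ligands, the γ-hydroxy ester then lactonises under acid, and recrystallisation of 5 raises the enantiomeric purity.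

Step 3
Reactants: 5 (5S)-5-[(1S)-4-methoxy-2-oxocyclohex-3-en-1-yl]oxolan-2-one
Product: 7 tricyclic enone lactone (13-oxo; 8(14)-ene; 7,10α-lactone bridge; 9β-H), via bridged carbinol 6 (not isolated)
Conditions: LiN(i-Pr)2 (1.1 equiv), THF, −78 → −30 °C; then 1 M HCl, THF, 0 → 23 °C
Reagents that add atoms: none
Why: Intramolecular Stork–Danheiser reaction: kinetic deprotonation of the unhindered lactone methylene C6 (in preference to the hindered C9 methine) gives the enolate that adds 5-exo to the vinylogous ester carbonyl C8, and acid then hydrolyses the enol ether and eliminates water to the C13 enone, the C7–O–C10 lactone bridging the α face of the new ring B (C6 fixed by the bridge; C9 and C10 untouched).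

Step 4
Reactants: 7 tricyclic enone lactone; 8 (2-bromoallyl)trimethylsilane
Product: 9 8β-(2-bromoallyl) keto lactone (13-oxo; 7,10α-lactone bridge; 9β-H; rings B/C cis)
Conditions: 8 (2.0 equiv), TiCl4 (1.2 equiv), CH2Cl2, −78 → −40 °C; then H2O
Reagents that add atoms: none
Why: Hosomi–Sakurai conjugate allylation: the silane attacks C8 from the exo (β) face, anti to the lactone bridge and cis to H9, the only mode that leaves ring C cis-fused on the bicyclo[2.2.1] frame, so the quaternary C8 follows from C9 and C10.

Step 5
Reactants: 9 8β-(2-bromoallyl) keto lactone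
Product: 10 tetracyclic hydroxy lactone (BCD rings; 13-OH; 16-methylene; 7,10α-lactone bridge)
Conditions: CrCl2 (6 equiv), NiCl2 (5 mol %), DMF, 50 °C; aq. NH4Cl
Reagents that add atoms: none
Why: Nozaki–Hiyama–Kishi reaction: the vinylchromium species formed from the vinyl bromide adds 5-exo to the C13 ketone and closes ring D, and the bridgehead carbinol C13 can only form on the face of the C15 arm, so its configuration follows from C8.

Step 6
Reactants: 10 tetracyclic hydroxy lactone
Product: 12 methyl ester diol (6β-CO2Me; 10α-OH; 13-OH; 16-methylene), via 6α-ester 11 (not isolated)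
Conditions: NaOMe (0.3 equiv), MeOH, 65 °C; AcOH
Reagents that add atoms: methanol (CO)
Why: Methoxide-catalysed transesterification opens the strained bicyclic lactone to the 6α-ester 11, whose C6–H then equilibrates through the ester enolate towards the 6β-ester 12 (trans to the C10 hydroxyl and unable to lactonise), residual 11 closing back to 10 on acid treatment and being recycled.

Step 7
Reactants: 12 methyl ester diol
Product: 13 keto ester (6β-CO2Me; 10-oxo; 13-OH; 16-methylene)
Conditions: Dess–Martin periodinane (1.3 equiv), NaHCO3, CH2Cl2, 0 → 23 °C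
Reagents that add atoms: none
Why: Dess–Martin oxidation converts the secondary C10 alcohol into the ketone under buffered conditions that leave the tertiary allylic C13 alcohol and the epimerisable C6 and C9 centres untouched.

Step 8
Reactants: 13 keto ester
Product: 14 enol triflate (10-OTf; 5(10)-ene; 6β-CO2Me; 13-OH; 16-methylene)
Conditions: KN(SiMe3)2 (2.2 equiv), THF, −78 °C; Comins' reagent (1.2 equiv), −78 °C; aq. NH4Cl
Reagents that add atoms: Comins' reagent, N-(5-chloropyridin-2-yl)bis(trifluoromethanesulfonyl)imide (Clc1ccc(nc1)N(S(=O)(=O)C(F)(F)F)S(=O)(=O)C(F)(F)F)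
Why: Kinetic enolate formation at the less hindered C5 methylene (the other α-carbon C9 is a hindered methine) and O-triflation give the C5=C10 enol triflate regioselectively at low temperature without touching C6 or C9.

Step 9
Reactants: 15 methyl pent-4-enoate; 16 methyl chloroformate
Product: 17 dimethyl 2-allylmalonate
Conditions: LiN(i-Pr)2 (2.1 equiv), THF, −78 °C; 16 (1.05 equiv); aq. NH4Cl
Reagents that add atoms: none
Why: Claisen-type C-acylation of the ester enolate with the chloroformate gives the malonate, the second equivalent of base absorbing the acidic malonate proton.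

Step 10
Reactants: 14 enol triflate; 17 dimethyl 2-allylmalonate
Product: 19 dimethyl 2-[3-(C10-yl)propyl]malonate of the BCD tricycle (5(10)-ene; 6β-CO2Me; 13-OH; 16-methylene), via alkylborane 18 (not isolated)
Conditions: 17 (1.6 equiv), 9-BBN (1.5 equiv), THF, 0 → 23 °C; then 14, Pd(dppf)Cl2 (5 mol %), AsPh3 (5 mol %), Cs2CO3 (3 equiv), DMF/H2O, 23 °C
Reagents that add atoms: none
Why: B-alkyl Suzuki–Miyaura coupling: anti-Markovnikov hydroboration of the terminal alkene of 17 gives the primary alkylborane, which is transferred to the vinyl triflate with the C5=C10 alkene kept in place and no stereocentre formed.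

Step 11
Reactants: 19 malonate of the BCD tricycle
Product: 20 dimethyl ester of the target gibberellin (7- and 18-methyl esters; 19,10-lactone)
Conditions: Mn(OAc)3·2H2O (2.5 equiv), AcOH, 65 °C, 0.005 M, argon
Reagents that add atoms: none
Why: Mn(OAc)3-based oxidative free-radical cyclisation: the malonyl radical at C4 adds 6-endo to the less substituted alkene carbon C5 from the α face (anti to the adjacent 6β-ester), the tertiary C10 radical is oxidised by a second equivalent of trivalent manganese, and the cation is trapped by the cis malonate carbonyl with loss of methyl acetate, so that C5, C10 and C4 (forced by the bridged lactone) are set in one step.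

Step 12
Reactants: 20 dimethyl ester of the target gibberellin
Product: 21 target gibberellin (ent-10,13-dihydroxy-20-norgibberell-16-ene-7,18,19-trioic acid 19,10-lactone)
Conditions: n-PrSLi (6 equiv), HMPA, 25 °C; then 1 M HCl
Reagents that add atoms: none
Why: Nucleophilic demethylation of both methyl esters by the thiolate at the methyl carbon leaves the tertiary-alkyl lactone, C6 and the acid-sensitive 13-hydroxy-16-ene unit untouched.

**Compound list**

1 | cyclohexane-1,3-dione | O=C1CCCC(=O)C1 | starting material
2 | 3-methoxycyclohex-2-en-1-one | COC1=CC(=O)CCC1 | intermediate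
3 | methyl 4-oxobutanoate | COC(=O)CCC=O | starting material
4 | methyl (4S)-4-hydroxy-4-[(1S)-4-methoxy-2-oxocyclohex-3-en-1-yl]butanoate (not isolated) | COC1=CC(=O)[C@@H](CC1)[C@@H](O)CCC(=O)OC | intermediate
5 | (5S)-5-[(1S)-4-methoxy-2-oxocyclohex-3-en-1-yl]oxolan-2-one | COC1=CC(=O)[C@@H](CC1)[C@@H]1CCC(=O)O1 | intermediate
6 | bridged carbinol (C6–C8 bond formed; 8β-OH; C13 enol ether kept; 7,10α-lactone; not isolated) | COC1=C[C@]2(O)[C@H]3C[C@H](OC3=O)[C@@H]2CC1 | intermediate
7 | tricyclic enone lactone (13-oxo; 8(14)-ene; 7,10α-lactone bridge; 9β-H) | O=C1C=C2[C@H]3C[C@H](OC3=O)[C@@H]2CC1 | intermediate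
8 | (2-bromoallyl)trimethylsilane | C=C(Br)C[Si](C)(C)C | starting material
9 | 8β-(2-bromoallyl) keto lactone (13-oxo; 7,10α-lactone bridge; 9β-H; rings B/C cis) | C=C(Br)C[C@]12CC(=O)CC[C@H]1[C@@H]3C[C@H]2C(=O)O3 | intermediate
10 | tetracyclic hydroxy lactone (BCD rings; 13-OH; 16-methylene; 7,10α-lactone bridge) | C=C1C[C@]23C[C@@]1(O)CC[C@H]2[C@@H]1C[C@H]3C(=O)O1 | intermediate
11 | 6α-ester diol (6α-CO2Me; 10α-OH; 13-OH; 16-methylene; not isolated) | C=C1C[C@]23C[C@@]1(O)CC[C@H]2[C@@H](O)C[C@H]3C(=O)OC | intermediate
12 | methyl ester diol (6β-CO2Me; 10α-OH; 13-OH; 16-methylene) | C=C1C[C@]23C[C@@]1(O)CC[C@H]2[C@@H](O)C[C@@H]3C(=O)OC | intermediate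
13 | keto ester (6β-CO2Me; 10-oxo; 13-OH; 16-methylene; 9β-H) | C=C1C[C@]23C[C@@]1(O)CC[C@H]2C(=O)C[C@@H]3C(=O)OC | intermediate
14 | enol triflate (10-OTf; 5(10)-ene; 6β-CO2Me; 13-OH; 16-methylene) | C=C1C[C@]23C[C@@]1(O)CC[C@H]2C(OS(=O)(=O)C(F)(F)F)=C[C@@H]3C(=O)OC | intermediate
15 | methyl pent-4-enoate | C=CCCC(=O)OC | starting material
16 | methyl chloroformate | COC(Cl)=O | starting material
17 | dimethyl 2-allylmalonate | C=CCC(C(=O)OC)C(=O)OC | intermediate
18 | dimethyl 2-[3-(9-borabicyclo[3.3.1]nonan-9-yl)propyl]malonate (not isolated) | COC(=O)C(CCCB1C2CCCC1CCC2)C(=O)OC | intermediate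
19 | dimethyl 2-[3-(C10-yl)propyl]malonate of the BCD tricycle (5(10)-ene; 6β-CO2Me; 13-OH; 16-methylene; 9β-H) | C=C1C[C@]23C[C@@]1(O)CC[C@H]2C(CCCC(C(=O)OC)C(=O)OC)=C[C@@H]3C(=O)OC | intermediate
20 | dimethyl ester of the target gibberellin (7- and 18-methyl esters; 19,10-lactone) | C=C1C[C@]23C[C@@]1(O)CC[C@H]2[C@@]12CCC[C@@](C(=O)OC)(C(=O)O1)[C@H]2[C@@H]3C(=O)OC | intermediate
21 | target gibberellin (ent-10,13-dihydroxy-20-norgibberell-16-ene-7,18,19-trioic acid 19,10-lactone) | C=C1C[C@]23C[C@@]1(O)CC[C@H]2[C@@]12CCC[C@@](C(=O)O)(C(=O)O1)[C@H]2[C@@H]3C(=O)O | target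

**Step count and risk**

Total steps: 12. Longest linear sequence: 11 steps (steps 1–8 and 10–12; step 9 makes the side-chain reagent).

The three steps most likely to fail:

Step 11 (key radical annulation). The malonyl radical must attack C5 from the α face, guided mainly by the 6β-ester, and its addition to the 16-methylene group of a second molecule has to be suppressed by dilution. The fallback sets out from 19 and uses the free malonic acid, which enolises far more easily, reacts at room temperature and closes the lactone through its own carboxyl group. LiOH (2.2 equiv, THF/H2O, 0 °C) hydrolyses only the two unhindered malonate esters and gives the malonic acid F1. Mn(OAc)3·2H2O in AcOH at 25 °C then effects the double annulation (ring A and lactone) to the target's 7-methyl ester F2. n-PrSLi in HMPA removes the remaining methyl group, and the route is rejoined at the target 21.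

Step 3 (bridged Stork–Danheiser closure). The lithium aldolate is strained and can revert, and deprotonation at C9 instead of C6 would eject the lactone carboxylate. The fallback sets out from 5 and makes the ring closure irreversible under Lewis-acid conditions. LiN(SiMe3)2 with Me3SiCl present as an internal quench (THF, −78 °C) gives the trimethylsilyl ketene acetal F3. Me3SiOTf (10 mol %, CH2Cl2, −78 °C) activates the vinylogous ester, and the ketene acetal adds to C8 in an intramolecular Mukaiyama-type reaction with silyl transfer to give the silyl ether F4. Aqueous HCl then hydrolyses F4 by way of carbinol 6, and the route is rejoined at 7.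

Step 2 (asymmetric anti aldol reaction). The anti selectivity of the ring-locked enolate is reliable, but the enantioselectivity of chiral dialkylboron enolates of this type is usually only moderate to good, and the vinylogous ester must enolise at C9 and not at C12. The fallback sets out from 2 and replaces the stoichiometric chiral boron enolate by a catalytic chiral Lewis acid acting on a preformed tin enolate. LiN(i-Pr)2 and then Bu3SnCl (THF, −78 °C) convert 2 into the tributyltin enolate F5. AgOTf and (R)-BINAP (10 mol % each, THF, −20 °C; the ligand enantiomer is chosen to give the 9S,10S adduct) then catalyse the anti-selective aldol addition of F5 to 3. Work-up with aqueous KF gives hydroxy ester 4, at which the route is rejoined.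

**Further compounds**

F1 | step 11 | 2-[3-(C10-yl)propyl]malonic acid of the BCD tricycle (5(10)-ene; 6β-CO2Me; 13-OH; 16-methylene) | C=C1C[C@]23C[C@@]1(O)CC[C@H]2C(CCCC(C(=O)O)C(=O)O)=C[C@@H]3C(=O)OC
F2 | step 11 | 7-methyl ester of the target gibberellin (18-acid; 19,10-lactone) | C=C1C[C@]23C[C@@]1(O)CC[C@H]2[C@@]12CCC[C@@](C(=O)O)(C(=O)O1)[C@H]2[C@@H]3C(=O)OC
F3 | step 3 | (6S)-3-methoxy-6-[(2S)-5-(trimethylsilyloxy)-2,3-dihydrofuran-2-yl]cyclohex-2-en-1-one | COC1=CC(=O)[C@@H](CC1)[C@@H]1CC=C(O[Si](C)(C)C)O1
F4 | step 3 | trimethylsilyl ether of bridged carbinol 6 (8β-OSiMe3; C13 enol ether kept; 7,10α-lactone) | COC1=C[C@]2(O[Si](C)(C)C)[C@H]3C[C@H](OC3=O)[C@@H]2CC1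
F5 | step 2 | 4-methoxy-2-(tributylstannyloxy)cyclohexa-1,3-diene | COC1=CC(O[Sn](CCCC)(CCCC)CCCC)=CCC1
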